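The ten-membered carbocycle (C1–C10, germacrane numbering) is cut at C3–C4, inside the C2–C3 ethano bridge that separates its two cis ring alkenes, C1=C10 and C4=C5. In one operation a 9-BBN borane grown at C3 from the terminal C2=C3 vinyl group of a C10=C1–C2=C3 diene (C2 cis to C9) is coupled intramolecularly (B-alkyl Suzuki–Miyaura) with a Z-configured C4 alkenyl iodide, forming C3–C4 and closing the ring with both alkene geometries already fixed. The precursor is a seco trans-butyrolactone (C12,C6-olide, methylene masked as the dimethylamine adduct) carrying the iodoalkene on C6 and, on C7, the C8/C9 diester chain that ends in the C10 dienyl acetal; all four stereocentres are set beforehand.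

Key step: step 22

Remark: germacrane numbering is used for all intermediates (C12 lactone carbonyl, C13 methylene, C14 formyl carbon, C15 hydroxymethyl carbon). The amine-masked compounds are drawn as the C11 epimer with the aminomethyl group trans to the C8 branch, a centre that is erased in the last step. Compounds 10 and 28 are taken as purchased.

Step 1
Reactants: 1 diethyl (S)-malate; 2 allyl bromide
Product: 4 diethyl (2S,3R)-3-allyl-2-hydroxybutanedioate, via dilithium alkoxide enolate 3 (not isolated)
Conditions: LiN(i-Pr)2 (2.1 equiv), THF, −78 → −20 °C; then 2, −78 → −5 °C; aqueous work-up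
Reagents that add atoms: none
Why: Fráter–Seebach alkylation, in which the lithium-chelated alkoxide enolate 3 is allylated on the face anti to the C8 alkoxide, so the malate stereocentre sets C7 (3R, anti to the hydroxyl), the minor syn isomer being removed by chromatography.

Step 2
Reactants: 4 diethyl (2S,3R)-3-allyl-2-hydroxybutanedioate
Product: 5 (2S,3S)-3-(hydroxymethyl)hex-5-ene-1,2-diol
Conditions: LiAlH4, THF, 0 °C → reflux; aqueous work-up
Reagents that add atoms: none
Why: Hydride reduction of both esters to primary alcohols by LiAlH4, which leaves the isolated alkene and both stereocentres untouched.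

Step 3
Reactants: 5 (2S,3S)-3-(hydroxymethyl)hex-5-ene-1,2-diol
Product: 6 [(2S,4S,5S)-5-allyl-2-(4-methoxyphenyl)-1,3-dioxan-4-yl]methanol
Conditions: 4-MeOC6H4CH(OMe)2 (1.1 equiv), CSA (cat.), DMF, rt, reduced pressure
Reagents that add atoms: 4-methoxybenzaldehyde dimethyl acetal, COc1ccc(C(OC)OC)cc1
Why: Thermodynamic acetalisation, in which the 1,3-dioxane across O6 and O8 with aryl, C9 and allyl groups all equatorial is the most stable ring, so the C9 primary alcohol stays free and the acetal carbon is set with the aryl group equatorial under equilibrating acid catalysis.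

Step 4
Reactants: 6 [(2S,4S,5S)-5-allyl-2-(4-methoxyphenyl)-1,3-dioxan-4-yl]methanol
Product: 7 triethylsilyl ether of 6 at O9
Conditions: Et3SiCl, imidazole, CH2Cl2, 0 °C
Reagents that add atoms: chlorotriethylsilane, CC[Si](Cl)(CC)CC
Why: Standard silylation of the free primary alcohol with a silyl chloride and imidazole.

Step 5
Reactants: 7 triethylsilyl ether of 6
Product: 8 (2S,3S)-2-allyl-3-[(4-methoxybenzyl)oxy]-4-[(triethylsilyl)oxy]butan-1-ol
Conditions: i-Bu2AlH (3 equiv), CH2Cl2, −78 → 0 °C; aqueous work-up
Reagents that add atoms: none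
Why: Regioselective reductive opening of a 4-methoxybenzylidene acetal, in which the aluminium reagent binds the less hindered primary oxygen O6 and delivers hydride to the oxocarbenium ion, so the PMB group stays on the secondary O8 and the C6 alcohol is released.

Step 6
Reactants: 8 (2S,3S)-2-allyl-3-[(4-methoxybenzyl)oxy]-4-[(triethylsilyl)oxy]butan-1-ol
Product: 9 (2R,3S)-2-allyl-3-[(4-methoxybenzyl)oxy]-4-[(triethylsilyl)oxy]butanal
Conditions: DMP, pyridine, CH2Cl2, 0 °C → rt
Reagents that add atoms: none
Why: Dess–Martin oxidation under buffered, non-basic conditions gives the C6 aldehyde without epimerising C7 or eliminating the β-alkoxy group.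

Step 7
Reactants: 9 (2R,3S)-2-allyl-3-[(4-methoxybenzyl)oxy]-4-[(triethylsilyl)oxy]butanal; 10 tert-butyldimethyl(prop-2-yn-1-yloxy)silane
Product: 12 C6-epimeric propargylic alcohols, via lithium acetylide 11 (not isolated)
Conditions: 10, n-BuLi, THF, −78 °C; then 9, −78 °C; aqueous work-up
Reagents that add atoms: none
Why: 1,2-Addition of a lithium acetylide to an aldehyde, the C6 epimers being carried on together because C6 is reset in steps 8 and 9.

Step 8
Reactants: 12 C6-epimeric propargylic alcohols
Product: 13 ynone (C6 ketone)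
Conditions: DMP, pyridine, CH2Cl2, 0 °C
Reagents that add atoms: none
Why: Dess–Martin oxidation of the propargylic alcohols converges both epimers on one ynone.

Step 9
Reactants: 13 ynone
Product: 14 (6S)-propargylic alcohol
Conditions: Ru[(S,S)-TsDPEN](p-cymene) (2 mol %), i-PrOH, rt
Reagents that add atoms: none
Why: Noyori asymmetric transfer hydrogenation of an ynone, in which the (S,S)-catalyst delivers hydride under reagent control with the alkyne in the place of the aryl group to give the 6S carbinol, the base-free conditions sparing the epimerisable C7 centre.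

Step 10
Reactants: 14 (6S)-propargylic alcohol
Product: 16 Z-iodoalkenyl alcohol, via cyclic vinylalanate 15 (not isolated)
Conditions: NaAlH2(OCH2CH2OMe)2 (1.5 equiv), THF, 0 °C → rt; then I2 (1.2 equiv), THF, −78 °C
Reagents that add atoms: iodine, II
Why: Hydroxyl-directed trans-hydroalumination of a propargylic alcohol, in which the O6-bound aluminium hydride delivers hydride to C5 and aluminium to C4 within a five-membered alanate, and iodinolysis with retention gives the alkenyl iodide with iodine cis to C6 (Z).

Step 11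
Reactants: 16 Z-iodoalkenyl alcohol
Product: 19 lactol, via terminal diol 17 (not isolated), via hydroxy aldehyde 18 (not isolated)
Conditions: OsO4 (2 mol %), NaIO4 (3 equiv), 2,6-lutidine, dioxane/H2O 3:1, rt
Reagents that add atoms: sodium periodate (oxygen source by way of OsO4), [Na+].[O-]I(=O)(=O)=O
Why: Lemieux–Johnson oxidation, in which OsO4 dihydroxylates the monosubstituted alkene in preference to the electron-poor trisubstituted iodoalkene, periodate cleaves the diol and the C12 aldehyde is trapped by O6 as the five-membered lactol.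

Step 12
Reactants: 19 lactol
Product: 20 trans-lactone (12,6-olide)
Conditions: TEMPO (10 mol %), PhI(OAc)2 (1.5 equiv), CH2Cl2, rt
Reagents that add atoms: none
Why: Oxoammonium-mediated oxidation of a lactol to the γ-lactone, mild enough for the iodoalkene, the PMB ether and both silyl ethers.

Step 13
Reactants: 20 trans-lactone
Product: 24 α-methylene lactone, via lithium enolate 21 (not isolated), via Mannich base 22 (not isolated), via trimethylammonium iodide 23 (not isolated)
Conditions: LiN(i-Pr)2, THF, −78 °C; CH2=NMe2 I, −78 °C → rt; then MeI, MeOH, rt; then aq. NaHCO3/CH2Cl2, rt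
Reagents that add atoms: dimethylmethyleneiminium iodide, C=[N+](C)C.[I-]
Why: α-Methylenation of a lactone by Mannich reaction of its lithium enolate with the iminium salt (attack anti to the C7 branch), exhaustive N-methylation and base-induced Hofmann-type elimination.

Step 14
Reactants: 24 α-methylene lactone
Product: 25 C9 primary alcohol
Conditions: PPTS (cat.), MeOH/CH2Cl2 1:1, 0 °C
Reagents that add atoms: none
Why: Acid-catalysed methanolysis removes the primary triethylsilyl ether much faster than the tert-butyldimethylsilyl ether, and no acetal is present yet.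

Step 15
Reactants: 25 C9 primary alcohol
Product: 26 C9 aldehyde
Conditions: DMP, pyridine, CH2Cl2, 0 °C; used crude
Reagents that add atoms: none
Why: Dess–Martin oxidation gives the α-alkoxy aldehyde under non-basic conditions, so C8 is not epimerised.

Step 16
Reactants: 27 3,3-diethoxyprop-1-yne; 28 vinylmagnesium bromide (CH2=CHMgBr)
Product: 31 (3Z)-5,5-diethoxy-4-iodopenta-1,3-diene, via vinylcopper 29 (not isolated), via dienylcopper 30 (not isolated)
Conditions: 28, CuBr·SMe2, Et2O/THF, −40 °C; then 27, −40 → −20 °C; then I2, −78 → 0 °C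
Reagents that add atoms: iodine, II
Why: Syn-carbocupration of a propargylic acetal, in which the vinyl group adds to the terminal alkyne carbon and copper to the acetal-bearing carbon on the same side, and iodinolysis with retention gives the iodide with iodine cis to the vinyl group.

Step 17
Reactants: 26 C9 aldehyde; 31 (3Z)-5,5-diethoxy-4-iodopenta-1,3-diene
Product: 34 C9 alcohol, via dienyllithium 32 (not isolated), via dienylmagnesium bromide 33 (not isolated)
Conditions: 31, t-BuLi (2 equiv), Et2O, −78 °C; MgBr2·OEt2, −78 °C; then 26 precomplexed with MgBr2·OEt2, CH2Cl2, −78 °C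
Reagents that add atoms: none
Why: Iodine–lithium exchange and transmetalation to magnesium keep the alkene geometry, and the addition follows the Cram-chelate model, in which magnesium bridges the aldehyde oxygen and the PMB-ether oxygen on C8 and the nucleophile attacks from the side of H8 away from the C7 branch, setting C9 (S, syn to O8), while the aldehyde reacts far faster than the lactone or its methylene group at −78 °C.

Step 18
Reactants: 34 C9 alcohol
Product: 35 C9 acetate
Conditions: Ac2O, pyridine, DMAP (cat.), CH2Cl2, 0 °C → rt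
Reagents that add atoms: acetic anhydride, CC(=O)OC(C)=O
Why: Acetylation of the secondary allylic alcohol by nucleophilic catalysis.

Step 19
Reactants: 35 C9 acetate
Product: 36 C8 alcohol
Conditions: DDQ, CH2Cl2/aq. NaH2PO4–Na2HPO4 buffer (pH 7) 10:1, 0 °C
Reagents that add atoms: none
Why: Oxidative cleavage of the PMB ether by DDQ (hydride abstraction at the electron-rich benzylic position, then hydrolysis of the oxocarbenium ion), with the hindered diene, acetal, acetate and silyl ether inert and no amine present.

Step 20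
Reactants: 36 C8 alcohol; 37 (R)-2-methylbutanoic acid
Product: 38 C8,C9 diester with free methylene lactone
Conditions: DCC, DMAP, CH2Cl2, 0 °C → rt
Reagents that add atoms: none
Why: Steglich esterification of the C8 alcohol with the enantiopure acid, run at once on fresh 36 so that acylation outpaces acetyl migration from O9 or translactonisation onto O8, the α-alkyl acid not racemising under carbodiimide/DMAP activation.

Step 21
Reactants: 38 C8,C9 diester with free methylene lactone
Product: 39 seco precursor (dimethylamine adduct)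
Conditions: Me2NH (2 M in THF), THF, 0 °C
Reagents that add atoms: dimethylamine, CNC
Why: Aza-Michael addition of the secondary amine to the α-methylene lactone, much faster than aminolysis of the esters, with protonation of the enolate giving the C11 epimer that has the aminomethyl group trans to the C8 branch.

Step 22
Reactants: 39 seco precursor
Product: 41 macrocycle, via C3 alkylborane 40 (not isolated)
Conditions: 9-BBN dimer (1.5 equiv), THF, 0 °C → rt; H2O; then slow addition (12 h) to PdCl2(dppf) (20 mol %), AsPh3 (40 mol %), Cs2CO3 (3 equiv), DMF/THF/H2O, 50 °C, 0.002 M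
Reagents that add atoms: none
Why: 9-BBN adds across the only unhindered, monosubstituted alkene (C2=C3) with boron on C3, leaving the trisubstituted C1=C10 bond, the iodoalkene and the amine-masked lactone alone; zerovalent palladium then inserts into the C4–I bond, the base-activated primary alkyl group passes from boron to divalent palladium, and reductive elimination joins C3 to C4 with retention of the C4=C5 geometry. The closest known reaction type is the B-alkyl Suzuki–Miyaura macrocyclisation that follows chemoselective hydroboration of the terminal alkene of a 1,3-diene. The ten-membered carbocycle is closed head-to-tail between the C3 nucleophile and the C4 electrophile through an eleven-membered palladacycle, the C4=C5 bond ending up inside the ring. No stereocentre is formed, and both ring alkenes keep the cis ring geometry installed in steps 10 and 16. The step needs ring closure to beat oligomerisation, which high dilution and slow addition should secure, and C–I insertion to beat ionisation of the allylic C9 acetate, which the much faster oxidative addition into the alkenyl iodide should secure; excess 9-BBN covers reversible complexation by the tertiary amine.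

Step 23
Reactants: 41 macrocycle
Product: 42 C15 alcohol / C14 aldehyde (amine adduct)
Conditions: 1 M aq. HCl, THF, 0 °C → rt; NaHCO3 work-up
Reagents that add atoms: water, O
Why: Aqueous acid hydrolyses the diethyl acetal of the enal and cleaves the primary allylic silyl ether in one operation while the protonated amine is inert, both ring alkenes being electron-poor enough to resist transannular cyclisation.

Step 24
Reactants: 42 C15 alcohol / C14 aldehyde (amine adduct)
Product: 44 target CNP0247637.4, via trimethylammonium iodide 43 (not isolated)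
Conditions: MeI, THF, rt; then aq. NaHCO3/CH2Cl2, rt
Reagents that add atoms: none
Why: Quaternisation of the tertiary amine and bicarbonate-induced E1cB (Hofmann-type) elimination of trimethylamine regenerate the α-methylene lactone without touching the esters, the enal or the free alcohol.

Compound list

1 | diethyl (S)-malate, diethyl (2S)-2-hydroxybutanedioate | CCOC(=O)[C@@H](O)CC(=O)OCC | starting material
2 | allyl bromide, 3-bromoprop-1-ene | C=CCBr | starting material
3 | dilithium alkoxide enolate of 1 | CCOC(=O)[C@@H](O[Li])C=C(O[Li])OCC | intermediate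
4 | diethyl (2S,3R)-3-allyl-2-hydroxybutanedioate (ester carbons C9 and C6, carbinol C8, allylated carbon C7) | CCOC(=O)[C@@H](O)[C@@H](CC=C)C(=O)OCC | intermediate
5 | (2S,3S)-3-(hydroxymethyl)hex-5-ene-1,2-diol | OC[C@@H](O)[C@@H](CC=C)CO | intermediate
6 | [(2S,4S,5S)-5-allyl-2-(4-methoxyphenyl)-1,3-dioxan-4-yl]methanol (O6,O8-acetal, all three ring substituents equatorial, free C9 alcohol) | OC[C@@H](O[C@@H](c1ccc(OC)cc1)OC2)[C@H]2CC=C | intermediate
7 | triethyl{[(2S,4S,5S)-5-allyl-2-(4-methoxyphenyl)-1,3-dioxan-4-yl]methoxy}silane | CC[Si](CC)(CC)OC[C@@H](O[C@@H](c1ccc(OC)cc1)OC2)[C@H]2CC=C | intermediate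
8 | (2S,3S)-2-allyl-3-[(4-methoxybenzyl)oxy]-4-[(triethylsilyl)oxy]butan-1-ol | CC[Si](CC)(CC)OC[C@@H](OCc1ccc(OC)cc1)[C@@H](CC=C)CO | intermediate
9 | (2R,3S)-2-allyl-3-[(4-methoxybenzyl)oxy]-4-[(triethylsilyl)oxy]butanal | CC[Si](CC)(CC)OC[C@@H](OCc1ccc(OC)cc1)[C@@H](CC=C)C=O | intermediate
10 | tert-butyldimethyl(prop-2-yn-1-yloxy)silane | C#CCO[Si](C)(C)C(C)(C)C | starting material
11 | lithium acetylide of 10 | [Li]C#CCO[Si](C)(C)C(C)(C)C | intermediate
12 | (5S,6S)-5-allyl-1-[(tert-butyldimethylsilyl)oxy]-6-[(4-methoxybenzyl)oxy]-7-[(triethylsilyl)oxy]hept-2-yn-4-ol, both epimers at the carbinol (C6) | CC[Si](CC)(CC)OC[C@@H](OCc1ccc(OC)cc1)[C@@H](CC=C)C(O)C#CCO[Si](C)(C)C(C)(C)C | intermediate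
13 | (5R,6S)-5-allyl-1-[(tert-butyldimethylsilyl)oxy]-6-[(4-methoxybenzyl)oxy]-7-[(triethylsilyl)oxy]hept-2-yn-4-one | CC[Si](CC)(CC)OC[C@@H](OCc1ccc(OC)cc1)[C@@H](CC=C)C(=O)C#CCO[Si](C)(C)C(C)(C)C | intermediate
14 | (4S,5S,6S)-5-allyl-1-[(tert-butyldimethylsilyl)oxy]-6-[(4-methoxybenzyl)oxy]-7-[(triethylsilyl)oxy]hept-2-yn-4-ol | CC[Si](CC)(CC)OC[C@@H](OCc1ccc(OC)cc1)[C@@H](CC=C)[C@H](O)C#CCO[Si](C)(C)C(C)(C)C | intermediate
15 | sodium alkoxy(alkenyl)bis(2-methoxyethoxy)aluminate of 14, five-membered ring O6–Al–C4=C5–C6 | [Na+].COCCO[Al-]1(OCCOC)O[C@H](C=C1CO[Si](C)(C)C(C)(C)C)[C@H](CC=C)[C@@H](CO[Si](CC)(CC)CC)OCc2ccc(OC)cc2 | intermediate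
16 | (2Z,4S,5S,6S)-5-allyl-1-[(tert-butyldimethylsilyl)oxy]-2-iodo-6-[(4-methoxybenzyl)oxy]-7-[(triethylsilyl)oxy]hept-2-en-4-ol (iodine on C4, cis to C6) | CC[Si](CC)(CC)OC[C@@H](OCc1ccc(OC)cc1)[C@@H](CC=C)[C@H](O)/C=C(/CO[Si](C)(C)C(C)(C)C)I | intermediate
17 | terminal 1,2-diol from the allyl group of 16 (both carbinol epimers) | CC[Si](CC)(CC)OC[C@@H](OCc1ccc(OC)cc1)[C@@H](CC(O)CO)[C@H](O)/C=C(/CO[Si](C)(C)C(C)(C)C)I | intermediate
18 | C12 aldehyde (γ-hydroxy aldehyde) from 17 | CC[Si](CC)(CC)OC[C@@H](OCc1ccc(OC)cc1)[C@@H](CC=O)[C@H](O)/C=C(/CO[Si](C)(C)C(C)(C)C)I | intermediate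
19 | lactol of 18 (O6–C12 hemiacetal, both anomers) | C1C(O)O[C@H](/C=C(/CO[Si](C)(C)C(C)(C)C)I)[C@H]1[C@H](OCc2ccc(OC)cc2)CO[Si](CC)(CC)CC | intermediate
20 | (4S,5S)-5-[(1Z)-3-[(tert-butyldimethylsilyl)oxy]-2-iodoprop-1-en-1-yl]-4-[(1S)-1-[(4-methoxybenzyl)oxy]-2-[(triethylsilyl)oxy]ethyl]oxolan-2-one (trans 12,6-olide) | C1C(=O)O[C@H](/C=C(/CO[Si](C)(C)C(C)(C)C)I)[C@H]1[C@H](OCc2ccc(OC)cc2)CO[Si](CC)(CC)CC | intermediate
21 | lithium enolate of 20 | C1=C(O[Li])O[C@H](/C=C(/CO[Si](C)(C)C(C)(C)C)I)[C@H]1[C@H](OCc2ccc(OC)cc2)CO[Si](CC)(CC)CC | intermediate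
22 | (11R)-11-[(dimethylamino)methyl] derivative of 20 (Mannich base, trans to the C7 branch) | CN(C)C[C@@H]1C(=O)O[C@H](/C=C(/CO[Si](C)(C)C(C)(C)C)I)[C@H]1[C@H](OCc2ccc(OC)cc2)CO[Si](CC)(CC)CC | intermediate
23 | trimethylammonium iodide of 22 | C[N+](C)(C)C[C@@H]1C(=O)O[C@H](/C=C(/CO[Si](C)(C)C(C)(C)C)I)[C@H]1[C@H](OCc2ccc(OC)cc2)CO[Si](CC)(CC)CC.[I-] | intermediate
24 | 3-methylidene derivative of 20 (α-methylene lactone, stereocentres as in 20) | C=C1C(=O)O[C@H](/C=C(/CO[Si](C)(C)C(C)(C)C)I)[C@H]1[C@H](OCc2ccc(OC)cc2)CO[Si](CC)(CC)CC | intermediate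
25 | C9 primary alcohol from 24 (triethylsilyl group removed) | C=C1C(=O)O[C@H](/C=C(/CO[Si](C)(C)C(C)(C)C)I)[C@H]1[C@H](OCc2ccc(OC)cc2)CO | intermediate
26 | C9 aldehyde from 25 (α-PMB-oxy aldehyde, C8 S) | C=C1C(=O)O[C@H](/C=C(/CO[Si](C)(C)C(C)(C)C)I)[C@H]1[C@H](OCc2ccc(OC)cc2)C=O | intermediate
27 | 3,3-diethoxyprop-1-yne | C#CC(OCC)OCC | starting material
28 | vinylmagnesium bromide (CH2=CHMgBr) | C=C[Mg]Br | starting material
29 | vinylcopper (CH2=CHCu) | C=C[Cu] | intermediate
30 | (1,1-diethoxypenta-2,4-dien-2-yl)copper, copper cis to the vinyl group | C=C/C=C(\[Cu])C(OCC)OCC | intermediate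
31 | (3Z)-5,5-diethoxy-4-iodopenta-1,3-diene | C=C/C=C(\I)C(OCC)OCC | intermediate
32 | (1,1-diethoxypenta-2,4-dien-2-yl)lithium, lithium in the place of iodine in 31 | C=C/C=C(\[Li])C(OCC)OCC | intermediate
33 | (1,1-diethoxypenta-2,4-dien-2-yl)magnesium bromide, same geometry | C=C/C=C(\[Mg]Br)C(OCC)OCC | intermediate
34 | (6S,7S,8S,9S) C9 alcohol: 26 extended at C9 by the 1,1-diethoxypenta-2,4-dien-2-yl group (C10 bears C14 acetal, C2 cis to C9), C8-OPMB | C=C1C(=O)O[C@H](/C=C(/CO[Si](C)(C)C(C)(C)C)I)[C@H]1[C@H](OCc2ccc(OC)cc2)[C@@H](O)/C(C(OCC)OCC)=C\C=C | intermediate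
35 | C9 acetate of 34 | C=C1C(=O)O[C@H](/C=C(/CO[Si](C)(C)C(C)(C)C)I)[C@H]1[C@H](OCc2ccc(OC)cc2)[C@@H](OC(C)=O)/C(C(OCC)OCC)=C\C=C | intermediate
36 | C8 alcohol from 35 (PMB group removed) | C=C1C(=O)O[C@H](/C=C(/CO[Si](C)(C)C(C)(C)C)I)[C@H]1[C@H](O)[C@@H](OC(C)=O)/C(C(OCC)OCC)=C\C=C | intermediate
37 | (R)-2-methylbutanoic acid | CC[C@@H](C)C(=O)O | starting material
38 | C8 (2R)-2-methylbutanoate, C9 acetate, free α-methylene lactone | C=C1C(=O)O[C@H](/C=C(/CO[Si](C)(C)C(C)(C)C)I)[C@H]1[C@H](OC(=O)[C@H](C)CC)[C@@H](OC(C)=O)/C(C(OCC)OCC)=C\C=C | intermediate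
39 | (6S,7S,8S,9S,11R) seco precursor: 13-dimethylamino adduct of 38 with Z-C4 iodide, C15-OTBS, C14 diethyl acetal and terminal C2=C3 | CN(C)C[C@@H]1C(=O)O[C@H](/C=C(/CO[Si](C)(C)C(C)(C)C)I)[C@H]1[C@H](OC(=O)[C@H](C)CC)[C@@H](OC(C)=O)/C(C(OCC)OCC)=C\C=C | intermediate
40 | C3 B-alkyl-9-borabicyclo[3.3.1]nonane from 39 | CN(C)C[C@@H]1C(=O)O[C@H](/C=C(/CO[Si](C)(C)C(C)(C)C)I)[C@H]1[C@H](OC(=O)[C@H](C)CC)[C@@H](OC(C)=O)/C(C(OCC)OCC)=C\CCB2C3CCCC2CCC3 | intermediate
41 | (6R,7S,8S,9S,11R) macrocycle: ten-membered ring with both cis ring alkenes, C14 diethyl acetal, C15-OTBS, amine-masked lactone | CN(C)C[C@@H]1C(=O)O[C@@H]2/C=C(/CO[Si](C)(C)C(C)(C)C)CC/C=C(/C(OCC)OCC)[C@H](OC(C)=O)[C@@H](OC(=O)[C@H](C)CC)[C@@H]12 | intermediate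
42 | 13-dimethylamino-11,13-dihydro derivative of the target (C15 alcohol, C14 aldehyde) | CN(C)C[C@@H]1C(=O)O[C@@H]2/C=C(/CO)CC/C=C(/C=O)[C@H](OC(C)=O)[C@@H](OC(=O)[C@H](C)CC)[C@@H]12 | intermediate
43 | trimethylammonium iodide of 42 | C[N+](C)(C)C[C@@H]1C(=O)O[C@@H]2/C=C(/CO)CC/C=C(/C=O)[C@H](OC(C)=O)[C@@H](OC(=O)[C@H](C)CC)[C@@H]12.[I-] | intermediate
44 | CNP0247637.4: (6R,7S,8S,9S)-9-acetoxy-15-hydroxy-8-[(2R)-2-methylbutanoyloxy]-14-oxogermacra-1(10),4,11(13)-trien-12,6-olide (C2 cis to C9, C3 cis to C6) | C=C1C(=O)O[C@@H]2/C=C(/CO)CC/C=C(/C=O)[C@H](OC(C)=O)[C@@H](OC(=O)[C@H](C)CC)[C@@H]12 | target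

Total step count: 24. Longest linear sequence: 23 steps (steps 1–15 and 17–24; step 16 is the side branch).

Steps most likely to fail

Step 22. The ten-membered closure is slow, so intermolecular coupling to oligomers, protodeboronation of the C3 borane or ionisation of the allylic C9 acetate at zerovalent palladium may outrun it. The fallback keeps the C3–C4 bond but changes the organometallic partner. It sets out from 39, which is hydroborated as before (40) and oxidised with NaBO3·4H2O to the C3 primary alcohol F1. An Appel reaction (I2, PPh3, imidazole) gives the C3 primary iodide F2. Zinc dust with LiCl in THF inserts into the sp3 C–I bond in preference to the alkenyl C–I bond and gives the alkylzinc iodide F3 (not isolated). An intramolecular Negishi coupling (Pd(OAc)2, SPhos, THF, high dilution) then closes the ring and comes back to the route at 41.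

Step 17. The magnesium chelate may not hold, which would erode facial selectivity at C9; the lithiated acetal may lose ethoxide before transmetalation; or the nucleophile may attack the lactone. The fallback replaces halogen–metal exchange by a three-component union. It sets out from 27, 28 and 26: dienylcopper 30 from the carbocupration of step 16 is not iodinated but, in the presence of MgBr2·OEt2, added directly to aldehyde 26 at −78 °C. Organocopper additions to α-alkoxy aldehydes follow the chelate model, and the reagent never passes through the free dienyllithium. The fallback comes back to the route at 34 and makes no new compound (F0).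

Step 10. The C4 alanate may expel the neighbouring silyloxide to give an allene, and excess iodine may cyclise O6 onto the allyl group. The fallback builds the iodoalkene by polar addition. It sets out from ynone 13: conjugate hydroiodination (NaI, AcOH, MeCN, rt, anti addition) should give the Z-β-iodoenone F4 with iodine cis to C6. A Corey–Bakshi–Shibata reduction ((R)-2-methyl-CBS-oxazaborolidine, catecholborane, toluene, −78 °C, alkenyl group as the large substituent) should then set 6S and come back to the route at 16, so that steps 9 and 10 are skipped.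

Further compounds

F1 | step 22 | C3 primary alcohol from hydroboration–oxidation of 39 | CN(C)C[C@@H]1C(=O)O[C@H](/C=C(/CO[Si](C)(C)C(C)(C)C)I)[C@H]1[C@H](OC(=O)[C@H](C)CC)[C@@H](OC(C)=O)/C(C(OCC)OCC)=C\CCO
F2 | step 22 | C3 primary iodide | CN(C)C[C@@H]1C(=O)O[C@H](/C=C(/CO[Si](C)(C)C(C)(C)C)I)[C@H]1[C@H](OC(=O)[C@H](C)CC)[C@@H](OC(C)=O)/C(C(OCC)OCC)=C\CCI
F3 | step 22 | C3 alkylzinc iodide | CN(C)C[C@@H]1C(=O)O[C@H](/C=C(/CO[Si](C)(C)C(C)(C)C)I)[C@H]1[C@H](OC(=O)[C@H](C)CC)[C@@H](OC(C)=O)/C(C(OCC)OCC)=C\CC[Zn]I
F0 | step 17 | none | none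
F4 | step 10 | Z-β-iodoenone (C6 ketone, iodine on C4 cis to C6) | CC[Si](CC)(CC)OC[C@@H](OCc1ccc(OC)cc1)[C@@H](CC=C)C(=O)/C=C(/CO[Si](C)(C)C(C)(C)C)I
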